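The data were computed with constants of no real substance; scatter was added.

In this closed, stirred vessel starting material adds to partner to give mono adduct. The mono adduct can then be taken by more partner into double product or by more starting material into side product, or it can turn into its isomer.

| flask | starting material | partner | remark | time |
|---|---|---|---|---|
| epsilon | 0.65 mM | 1 mM | run made earlier |  |
| delta | 1.5 mM | 1 mM | run made earlier |  |
| zeta | 3.7 mM | 1 mM | run made earlier |  |
| red | 0.50 mM | 1.00 mM |  | 4.0 min |
| ochre | 1.0 mM | 1.00 mM |  | 4.0 min |
| violet | 2.0 mM | 1.00 mM |  | 4.0 min |
| grey | 4.0 mM | 1.00 mM |  | 4.0 min |

| run | time / s | mono adduct / % | starting material / % |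
|---|---|---|---|
| epsilon | 10.0 | 23 | 67 |
| epsilon | 20.0 | 33 | 48 |
| epsilon | 50.0 | 33 | 21 |
| epsilon | 120 | 26 | 5 |
| delta | 10.0 | 21 | 64 |
| delta | 20.0 | 24 | 47 |
| delta | 50.0 | 21 | 30 |
| delta | 120 | 18 | 12 |
| zeta | 15.0 | 15 | 57 |
| zeta | 40.0 | 1 | 42 |
| zeta | 80.0 | 1 | 35 |
| zeta | 120 | 3 | 28 |

(standard deviation of a reading: 2 percentage points)

- in percentages every species weighs as the starting material in it: one self-condensation product or side product counts as two
- candidate steps: starting material + partner -> mono adduct; partner + mono adduct -> double product; mono adduct <-> isomer of the product; 2 starting material -> self-condensation product; starting material + mono adduct -> side product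
- "hardly changes" means that all values lie within two and a half points (for a concentration: within two and a half percent of the largest)

* amount of mono adduct at the end, in percent of the starting material charged for red, ochre, violet, grey, in this order
* the course of these numbers from the first flask to the last (hardly changes / falls all the way / falls, then rises / rises all the way / rises, then falls)

Time is the first setting. By hand, a longer wait costs mono adduct once its peak is past, and the epsilon readings put that peak early: 33 % at 20.0 s, 33 % at 50.0 s, 26 % at 120 s. So at 4.0 min I am looking at a loss, and I ask which taker is there to cause it, partner or starting material.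

The starting material charge is the other setting, with partner held at 1.00 mM. Each addition removes one of each reagent, so it leaves their difference alone while both shrink, and the smaller one, the limiting reagent, loses the larger share of itself. So far as additions go, the comparison of the two takers therefore drifts toward whichever reagent was over from the start. I carry one number per flask; in grey it is 75.0 %, and I call it the surplus: starting material charged less partner charged, as a fraction of the starting material charged. A minus means partner is over.

At 120 s the readings follow it: surplus −53.8 % in epsilon gave 26 %, 33.3 % in delta gave 18 %, and 73.0 % in zeta gave 3 %. Red, at −100 %, has partner over, so that taker stays beside the mono adduct; the epsilon readings, with partner over too, fall from 33 % at 50.0 s to 26 % at 120 s. Ochre has surplus 0 %, with nothing over by the charges, so both takers shrink together and I expect it above red. I expect violet, at 50.0 %, between those delta and zeta readings, and grey under that zeta reading.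

The forecast gives 14 %, 18 %, 6 % and 1.5 %, a course that rises, then falls. Writing S for starting material and M for mono adduct, it says the side reaction “kills M once S is in excess”.

The flasks give 16.8 %, 21.5 %, 6.33 % and 0.323 %, a course that rises, then falls, and the forecast is right on both.

    starting material + partner → mono adduct (k = 47.0 L mol⁻¹ s⁻¹)
    partner + mono adduct → double product (k = 21.0 L mol⁻¹ s⁻¹)
    mono adduct ⇌ isomer of the product (K = 0.440, k = 0.0200 s⁻¹)
    2 starting material → self-condensation product (k = 1.40 L mol⁻¹ s⁻¹)
    starting material + mono adduct → side product (k = 20.0 L mol⁻¹ s⁻¹)

In red, at surplus −100 %, starting material was down to 3.31 % by 2.00 min with partner at 36.0 % of its own charge, and from then to 4.00 min double product went from 40.6 % to 57.1 % while side product went from 15.2 % to 15.9 %. In grey, at surplus 75.0 %, partner stood at 0 % by 2.00 min with starting material still at 27.7 % and side product already at 41.6 %, and mono adduct went from 1.21 % at that time to 0.323 % at 4.00 min.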